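**Strategy.** Fraxiresinol (furo[3,4-c]furan numbering) is cut at the O-5–C-6 bond of the oxolane that carries the guaiacyl group (ring C-3a, C-4, O-5, C-6, C-6a). The precursor is a monocyclic oxolane: syringyl at C-2, a tertiary OH and a CH2OH at C-3, and a 4-hydroxy-3-methoxybenzyl group at C-4, cis to the CH2OH. The key step exploits the free para-phenol of that benzyl group: DDQ oxidises its benzylic CH2 to a p-quinone methide (transient dearomatisation), and the cis CH2OH closes onto it 5-exo, which forms the C–O bond, the second ring and the last stereocentre at once. The other three stereocentres come from an organocatalytic glyoxylate aldol, a lactone enediolate aldol and an acid-catalysed etherification.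

Key step: step 9

Assumption: the free-hydroxyl diarylprolinol is taken to direct ethyl glyoxylate to the same enamine face as proline does, so the (R)-catalyst is specified in step 3; if the sense proves opposite, the (S)-catalyst is used.

**Step 1**
Reactants: 1 methyl 3-(4-hydroxy-3-methoxyphenyl)propanoate
Product: 2 methyl 3-[3-methoxy-4-(triisopropylsilyloxy)phenyl]propanoate
Conditions: iPr3SiCl, imidazole, DMAP (cat.), DMF, rt
Reagents that add atoms: triisopropylsilyl chloride, CC(C)[Si](Cl)(C(C)C)C(C)C
Why: Imidazole-promoted O-silylation of the phenol is a standard silyl ether formation, and the bulky aryl silyl ether should survive hydride, amide base and mild acid until fluoride removes it just before the key step.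

**Step 2**
Reactants: 2 methyl 3-[3-methoxy-4-(triisopropylsilyloxy)phenyl]propanoate
Product: 3 3-[3-methoxy-4-(triisopropylsilyloxy)phenyl]propanal
Conditions: iBu2AlH (1.05 equiv), toluene, −78 °C; MeOH, then aqueous potassium sodium tartrate
Reagents that add atoms: none
Why: Partial ester reduction with iBu2AlH at −78 °C should stop at the tetrahedral aluminium hemiacetal, which releases the aldehyde only on work-up.

**Step 3**
Reactants: 3 3-[3-methoxy-4-(triisopropylsilyloxy)phenyl]propanal; 4 ethyl glyoxylate (polymeric form, toluene solution)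
Product: 7 (3S,4S)-3-hydroxy-4-{[3-methoxy-4-(triisopropylsilyloxy)phenyl]methyl}oxolan-2-one, via aldol aldehyde 5 (not isolated), via diol ester 6 (not isolated)
Conditions: (R)-α,α-bis[3,5-bis(trifluoromethyl)phenyl]pyrrolidine-2-methanol (10 mol %), MeCN, H2O (3 equiv), rt; then MeOH, NaBH4, −20 °C; then 1 M HCl, rt
Reagents that add atoms: none
Why: Enamine-catalysed cross-aldol reaction followed by chemoselective aldehyde reduction and lactonisation: the hydroxyl of the diarylprolinol directs the highly electrophilic glyoxylate to one face of the E-enamine of 3, which should set the benzyl-bearing carbon (C-4 of 7, the later ring-fusion CH) as S, and immediate NaBH4 reduction prevents epimerisation of aldehyde 5, whereas the carbinol centre C-3 (mainly anti, hence cis in 7) is of no consequence because it is planarised in step 5.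

**Step 4**
Reactants: 8 syringaldehyde (4-hydroxy-3,5-dimethoxybenzaldehyde)
Product: 9 3,5-dimethoxy-4-(prop-2-enyloxy)benzaldehyde
Conditions: allyl bromide, K2CO3, acetone, reflux
Reagents that add atoms: allyl bromide, C=CCBr
Why: Williamson etherification of the phenoxide gives an allyl ether that keeps the syringyl ring a good cation donor for step 7, leaves no free syringyl phenol in the oxidation of step 9, and is removed at the end without acid or hydrogen.

**Step 5**
Reactants: 7 (3S,4S)-3-hydroxy-4-{[3-methoxy-4-(triisopropylsilyloxy)phenyl]methyl}oxolan-2-one; 9 3,5-dimethoxy-4-(prop-2-enyloxy)benzaldehyde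
Product: 11 (3R,4S)-3-{[3,5-dimethoxy-4-(prop-2-enyloxy)phenyl](hydroxy)methyl}-3-hydroxy-4-{[3-methoxy-4-(triisopropylsilyloxy)phenyl]methyl}oxolan-2-one (carbinol epimers), via dilithium enediolate 10 (not isolated)
Conditions: LiN(iPr)2 (2.2 equiv), THF, −78 to −30 °C; then 9, −78 °C; aqueous NH4Cl
Reagents that add atoms: none
Why: Aldol addition of a lactone enediolate (dianion of an α-hydroxy ester): the aldehyde should approach the planar enediolate 10 on the face anti to the C-4 arylmethyl group, which sets the quaternary carbinol C-3 as R with its hydroxyl cis to that group, while the new benzylic carbinol forms as an epimer mixture that converges in step 7.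

**Step 6**
Reactants: 11 aldol lactone (carbinol epimers)
Product: 12 (2S,3S)-1-[3,5-dimethoxy-4-(prop-2-enyloxy)phenyl]-2-(hydroxymethyl)-3-{[3-methoxy-4-(triisopropylsilyloxy)phenyl]methyl}butane-1,2,4-triol (C-1 epimers)
Conditions: LiAlH4 (4 equiv), THF, 0 °C; H2O, aqueous NaOH
Reagents that add atoms: none
Why: Hydride reduction of the lactone to the 1,4-diol should be fast at 0 °C, outrunning retro-aldol cleavage, and touches neither the aryl silyl ether, the allyl ether nor any stereocentre.

**Step 7**
Reactants: 12 tetraol (C-1 epimers)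
Product: 13 (2R,3S,4S)-2-[3,5-dimethoxy-4-(prop-2-enyloxy)phenyl]-3-(hydroxymethyl)-4-{[3-methoxy-4-(triisopropylsilyloxy)phenyl]methyl}oxolan-3-ol
Conditions: (+)-camphor-10-sulfonic acid (0.1 equiv), CH2Cl2, 0 °C to rt
Reagents that add atoms: none
Why: Acid-catalysed SN1 cyclodehydration (cycloetherification): the 4-alkoxy-3,5-dimethoxybenzylic carbinol ionises, only the primary hydroxyl on the arylmethyl-bearing carbon can capture the cation in a five-membered ring, and both carbinol epimers should converge on the 2R oxolane in which the aryl group is trans to the C-3 CH2OH and the C-4 arylmethyl groups, under kinetic as well as thermodynamic control.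

**Step 8**
Reactants: 13 silyl-protected oxolane
Product: 14 (2R,3S,4S)-2-[3,5-dimethoxy-4-(prop-2-enyloxy)phenyl]-4-[(4-hydroxy-3-methoxyphenyl)methyl]-3-(hydroxymethyl)oxolan-3-ol
Conditions: Bu4NF (1.1 equiv), AcOH (1.1 equiv), THF, 0 °C
Reagents that add atoms: none
Why: Fluoride-induced desilylation, driven by the strong Si–F bond, should free only the guaiacyl phenol and leave the allyl ether, the alcohols and the benzylic ether untouched.

**Step 9**
Reactants: 14 phenolic oxolane
Product: 16 (3R,3aS,6S,6aR)-3-[3,5-dimethoxy-4-(prop-2-enyloxy)phenyl]-6-(4-hydroxy-3-methoxyphenyl)tetrahydro-1H,3H-furo[3,4-c]furan-3a(4H)-ol, via p-quinone methide 15 (not isolated)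
Conditions: 2,3-dichloro-5,6-dicyano-1,4-benzoquinone (DDQ, 1.05 equiv), CH2Cl2, 0 °C to rt
Reagents that add atoms: none
Why: DDQ formally removes hydride from the benzylic CH2 para to the free guaiacyl hydroxyl, so that the arene is transiently dearomatised to p-quinone methide 15, and the primary hydroxyl of the C-3 CH2OH group, which sits cis to the methide-bearing substituent, then adds to the exocyclic methide carbon and rearomatises the ring. The closest known reactions are the DDQ oxidations of p-hydroxybenzyl lignans through quinone methides and the quinone methide closures that form furofurans in lignan biosynthesis. The one ring that forms is closed in the 5-exo-trig mode (oxa-1,6-addition), and only a cis ring fusion is possible. The new benzylic stereocentre is controlled by the substrate: in the envelope-like transition state the aryl group should take the exo (convex) position, trans to the CH2 of the first oxolane, and because closure is reversible in the presence of the acidic hydroquinone the more stable exo isomer should also be the thermodynamic product. The step needs chemoselective oxidation at the guaiacyl CH2 rather than at the syringyl benzylic ether CH or at the product, which is secured by there being one free phenol only, one equivalent of oxidant and low temperature. O-capture rather than C-capture, and a five- rather than a four-membered ring, are secured by the primary hydroxyl being the only nucleophile that reaches the methide carbon without strain.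

**Step 10**
Reactants: 16 fraxiresinol allyl ether
Product: 17 fraxiresinol, (3R,3aS,6S,6aR)-3-(4-hydroxy-3,5-dimethoxyphenyl)-6-(4-hydroxy-3-methoxyphenyl)tetrahydro-1H,3H-furo[3,4-c]furan-3a(4H)-ol
Conditions: Pd(PPh3)4 (5 mol %), morpholine (5 equiv), THF, rt
Reagents that add atoms: none
Why: Tsuji–Trost-type deallylation, in which the palladium catalyst ionises the aryl allyl ether to a π-allyl complex and phenoxide and morpholine traps the allyl group, should leave the benzylic ethers and all four stereocentres unaffected.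

**Compound list**
1 | methyl 3-(4-hydroxy-3-methoxyphenyl)propanoate | COC(=O)CCc1ccc(O)c(OC)c1 | starting material
2 | methyl 3-[3-methoxy-4-(triisopropylsilyloxy)phenyl]propanoate | COC(=O)CCc1ccc(O[Si](C(C)C)(C(C)C)C(C)C)c(OC)c1 | intermediate
3 | 3-[3-methoxy-4-(triisopropylsilyloxy)phenyl]propanal | O=CCCc1ccc(O[Si](C(C)C)(C(C)C)C(C)C)c(OC)c1 | intermediate
4 | ethyl glyoxylate | CCOC(=O)C=O | starting material
5 | ethyl (2S,3R)-3-formyl-2-hydroxy-4-[3-methoxy-4-(triisopropylsilyloxy)phenyl]butanoate (aldol aldehyde) | CCOC(=O)[C@@H](O)[C@H](C=O)Cc1ccc(O[Si](C(C)C)(C(C)C)C(C)C)c(OC)c1 | intermediate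
6 | ethyl (2S,3S)-2-hydroxy-3-(hydroxymethyl)-4-[3-methoxy-4-(triisopropylsilyloxy)phenyl]butanoate (diol ester) | CCOC(=O)[C@@H](O)[C@H](CO)Cc1ccc(O[Si](C(C)C)(C(C)C)C(C)C)c(OC)c1 | intermediate
7 | (3S,4S)-3-hydroxy-4-{[3-methoxy-4-(triisopropylsilyloxy)phenyl]methyl}oxolan-2-one | O=C1OC[C@H](Cc2ccc(O[Si](C(C)C)(C(C)C)C(C)C)c(OC)c2)[C@@H]1O | intermediate
8 | syringaldehyde (4-hydroxy-3,5-dimethoxybenzaldehyde) | COc1cc(C=O)cc(OC)c1O | starting material
9 | 3,5-dimethoxy-4-(prop-2-enyloxy)benzaldehyde | C=CCOc1c(OC)cc(C=O)cc1OC | intermediate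
10 | dilithium (4S)-4-{[3-methoxy-4-(triisopropylsilyloxy)phenyl]methyl}-4,5-dihydrofuran-2,3-bis(olate) (dilithium enediolate) | [Li+].[Li+].[O-]C1=C([O-])[C@@H](Cc2ccc(O[Si](C(C)C)(C(C)C)C(C)C)c(OC)c2)CO1 | intermediate
11 | (3R,4S)-3-{[3,5-dimethoxy-4-(prop-2-enyloxy)phenyl](hydroxy)methyl}-3-hydroxy-4-{[3-methoxy-4-(triisopropylsilyloxy)phenyl]methyl}oxolan-2-one (carbinol epimers) | O=C1OC[C@H](Cc2ccc(O[Si](C(C)C)(C(C)C)C(C)C)c(OC)c2)[C@@]1(O)C(O)c3cc(OC)c(OCC=C)c(OC)c3 | intermediate
12 | (2S,3S)-1-[3,5-dimethoxy-4-(prop-2-enyloxy)phenyl]-2-(hydroxymethyl)-3-{[3-methoxy-4-(triisopropylsilyloxy)phenyl]methyl}butane-1,2,4-triol (C-1 epimers) | OC[C@H](Cc1ccc(O[Si](C(C)C)(C(C)C)C(C)C)c(OC)c1)[C@](O)(CO)C(O)c2cc(OC)c(OCC=C)c(OC)c2 | intermediate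
13 | (2R,3S,4S)-2-[3,5-dimethoxy-4-(prop-2-enyloxy)phenyl]-3-(hydroxymethyl)-4-{[3-methoxy-4-(triisopropylsilyloxy)phenyl]methyl}oxolan-3-ol | OC[C@@]1(O)[C@@H](Cc2ccc(O[Si](C(C)C)(C(C)C)C(C)C)c(OC)c2)CO[C@@H]1c3cc(OC)c(OCC=C)c(OC)c3 | intermediate
14 | (2R,3S,4S)-2-[3,5-dimethoxy-4-(prop-2-enyloxy)phenyl]-4-[(4-hydroxy-3-methoxyphenyl)methyl]-3-(hydroxymethyl)oxolan-3-ol | OC[C@@]1(O)[C@@H](Cc2ccc(O)c(OC)c2)CO[C@@H]1c3cc(OC)c(OCC=C)c(OC)c3 | intermediate
15 | 4-{[(3S,4S,5R)-5-[3,5-dimethoxy-4-(prop-2-enyloxy)phenyl]-4-hydroxy-4-(hydroxymethyl)oxolan-3-yl]methylidene}-2-methoxycyclohexa-2,5-dien-1-one (p-quinone methide) | OC[C@@]1(O)[C@@H](C=C2C=CC(=O)C(OC)=C2)CO[C@@H]1c3cc(OC)c(OCC=C)c(OC)c3 | intermediate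
16 | (3R,3aS,6S,6aR)-3-[3,5-dimethoxy-4-(prop-2-enyloxy)phenyl]-6-(4-hydroxy-3-methoxyphenyl)tetrahydro-1H,3H-furo[3,4-c]furan-3a(4H)-ol | COc1cc([C@H]2OC[C@]3(O)[C@@H](c4cc(OC)c(OCC=C)c(OC)c4)OC[C@H]23)ccc1O | intermediate
17 | fraxiresinol, (3R,3aS,6S,6aR)-3-(4-hydroxy-3,5-dimethoxyphenyl)-6-(4-hydroxy-3-methoxyphenyl)tetrahydro-1H,3H-furo[3,4-c]furan-3a(4H)-ol | COc1cc([C@H]2OC[C@]3(O)[C@@H](c4cc(OC)c(O)c(OC)c4)OC[C@H]23)ccc1O | target

**Step count.** Total: 10 steps. Longest linear sequence: 9 steps (steps 1, 2, 3, 5, 6, 7, 8, 9, 10); step 4 is a one-step side branch.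

**The three steps most likely to fail**

Step 9 (key step). What may go wrong: over-oxidation of the newly formed p-hydroxybenzylic ether, competing hydride abstraction at the syringyl benzylic ether, or poor exo/endo selectivity when the quinone methide is captured. The fallback replaces the direct capture by a stepwise closure under thermodynamic control. Setting out from 14, an excess of DDQ (2.2 equiv) in wet 1,4-dioxane is used on purpose to carry the oxidation through to the aryl ketone (4-hydroxy-3-methoxyphenyl)[(3S,4S,5R)-5-[3,5-dimethoxy-4-(prop-2-enyloxy)phenyl]-4-hydroxy-4-(hydroxymethyl)oxolan-3-yl]methanone F1. Reduction with NaBH4 and CeCl3·7H2O in MeOH at −78 °C (Luche conditions, near neutral, to avoid retro-aldol cleavage and epimerisation next to the ketone) should give the benzylic carbinol (2R,3S,4R)-2-[3,5-dimethoxy-4-(prop-2-enyloxy)phenyl]-4-[hydroxy(4-hydroxy-3-methoxyphenyl)methyl]-3-(hydroxymethyl)oxolan-3-ol F2 as an epimer mixture. Catalytic camphor-10-sulfonic acid in CH2Cl2 then closes the ring by SN1 cyclodehydration under equilibrating conditions, and the route is rejoined at 16.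

Step 5. What may go wrong: incomplete formation or aggregation of the dianion, retro-aldol loss of the adduct, or low facial selectivity at the quaternary centre. The fallback is a Lewis-acid Mukaiyama aldol reaction instead of a lithium dianion. Setting out from 7, Me3SiOTf and Et3N in CH2Cl2 should give the silyl ketene acetal (4S)-4-{[3-methoxy-4-(triisopropylsilyloxy)phenyl]methyl}-2,3-bis(trimethylsilyloxy)-4,5-dihydrofuran F3. With 9 and BF3·OEt2 at −78 °C this should add anti to the arylmethyl group through an open transition state. Dilute acid work-up removes both trimethylsilyl groups, and the route is rejoined at 11.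

Step 7. What may go wrong: a pinacol-type 1,2-shift of the benzylic cation next to the tertiary carbinol, or Friedel–Crafts capture of the cation by the guaiacyl ring (aryltetralin formation) instead of capture by oxygen. The fallback closes the ring through a syringyl quinone methide under nearly neutral conditions. Setting out from 12, Pd(PPh3)4 and morpholine remove the allyl group to give the phenolic tetraol (2S,3S)-1-(4-hydroxy-3,5-dimethoxyphenyl)-2-(hydroxymethyl)-3-{[3-methoxy-4-(triisopropylsilyloxy)phenyl]methyl}butane-1,2,4-triol F4. On gentle warming in MeCN–H2O with a trace of AcOH its p-hydroxybenzylic carbinol should lose water to a quinone methide, which the same primary hydroxyl captures to give (2R,3S,4S)-2-(4-hydroxy-3,5-dimethoxyphenyl)-3-(hydroxymethyl)-4-{[3-methoxy-4-(triisopropylsilyloxy)phenyl]methyl}oxolan-3-ol F5. Allyl bromide and K2CO3 in acetone then re-protect the only free phenol, and the route is rejoined at 13.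

**Further compounds**
F1 | step 9 | (4-hydroxy-3-methoxyphenyl)[(3S,4S,5R)-5-[3,5-dimethoxy-4-(prop-2-enyloxy)phenyl]-4-hydroxy-4-(hydroxymethyl)oxolan-3-yl]methanone | OC[C@@]1(O)[C@@H](C(=O)c2ccc(O)c(OC)c2)CO[C@@H]1c3cc(OC)c(OCC=C)c(OC)c3
F2 | step 9 | (2R,3S,4R)-2-[3,5-dimethoxy-4-(prop-2-enyloxy)phenyl]-4-[hydroxy(4-hydroxy-3-methoxyphenyl)methyl]-3-(hydroxymethyl)oxolan-3-ol (carbinol epimers) | OC[C@@]1(O)[C@@H](C(O)c2ccc(O)c(OC)c2)CO[C@@H]1c3cc(OC)c(OCC=C)c(OC)c3
F3 | step 5 | (4S)-4-{[3-methoxy-4-(triisopropylsilyloxy)phenyl]methyl}-2,3-bis(trimethylsilyloxy)-4,5-dihydrofuran | C[Si](C)(C)OC1=C(O[Si](C)(C)C)[C@@H](Cc2ccc(O[Si](C(C)C)(C(C)C)C(C)C)c(OC)c2)CO1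
F4 | step 7 | (2S,3S)-1-(4-hydroxy-3,5-dimethoxyphenyl)-2-(hydroxymethyl)-3-{[3-methoxy-4-(triisopropylsilyloxy)phenyl]methyl}butane-1,2,4-triol (C-1 epimers) | OC[C@H](Cc1ccc(O[Si](C(C)C)(C(C)C)C(C)C)c(OC)c1)[C@](O)(CO)C(O)c2cc(OC)c(O)c(OC)c2
F5 | step 7 | (2R,3S,4S)-2-(4-hydroxy-3,5-dimethoxyphenyl)-3-(hydroxymethyl)-4-{[3-methoxy-4-(triisopropylsilyloxy)phenyl]methyl}oxolan-3-ol | OC[C@@]1(O)[C@@H](Cc2ccc(O[Si](C(C)C)(C(C)C)C(C)C)c(OC)c2)CO[C@@H]1c3cc(OC)c(O)c(OC)c3
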